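Remarks on the chemistry (assumptions and design points, fixed before the route)

- Ring A is the acyl ring that carries the methoxy group; ring B is the ring with the free carboxyl. In each ring the carboxyl-bearing carbon is C1. Chain carbons of the open precursor are counted from the ester carbon (C1).
- Compounds 9, 11, 12 and 13 are drawn in keto form; they will be largely enolised.
- The aldol closure of the key step is classed as 6-(enolendo)-exo-trig. The label enolexo does not fit, because the reacting enolate double bond C2=C3 lies inside the new ring; only the minor ester-enolate form would be enolexo.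
- The acid used after the base in the key step is acetic acid. Dehydration is already base-driven, and mineral acid would endanger the dioxolane.
- The chain is assembled with an N-methoxy-N-methylamide made directly from the ester, not with an imidazolide. This saves a step and avoids handling a free β-ketal acid.
- Ring A is not made separately: the product of the key step serves both rings.
- The acid chloride is made under neutral conditions, and the ketals are removed before the final hydrogenolysis, not after it.

## Structural features

Microphyllinic acid is an achiral para-depside: two tetrasubstituted benzene rings joined only by an ester between the C1 carboxyl of ring A and the C4 oxygen of ring B. Ring A carries a hydrogen-bonded hydroxyl on C2, a methoxy group on C4 and a 2-oxoheptyl chain on C6. Ring B carries the free carboxyl on C1, a hydrogen-bonded hydroxyl on C2 and the same 2-oxoheptyl chain on C6, so the two rings share one carbon skeleton and one oxygen pattern. There is no stereocentre, so the problems are chemoselectivity and regiochemistry on two nearly identical resorcylate rings. The aryl ester is an activated ester that alkoxide, hydroxide or amines cleave, and the salicylic-type acid of ring B can decarboxylate in hot acid. Each ArCH2C(=O) ketone sits ortho to a carboxyl derivative and can close onto it (lactol, enol lactone, isocoumarin) under base or under acylating conditions. The real difficulty is to make a 2,6-disubstituted benzoate ester at one particular phenol while two ketones stay silent and four phenolic oxygens are told apart. The key step uses the fact that C1 (with its carboxyl), C2–O, C4–O and C6–CH2 of ring B are C2, C3, C5 and C7 of a 3,5,7,9-tetraoxotetradecanoate chain, so that joining C2 to C7 (ring bond C1–C6) gives the ring with every substituent in place.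

## Logic of the disconnections

23 to 22. The two O–CH2Ph bonds are cut: the ester oxygen of the ring B carboxyl and the ether oxygen on C2 of ring A. The free acid is the group most likely to decarboxylate or to close onto the neighbouring ketone, so it is unveiled last and under neutral conditions. The skeleton is not simplified, but every earlier step can then run on a neutral molecule. The forward step must leave the aryl ester and both ketones untouched.

22 to 21. The two ketone carbonyls are returned to dioxolanes (four C–O bonds). A free ketone next to an acylating centre would cyclise during the coupling, and the same mask directs the fold in step 6. The gain is that the ketones stay silent through every basic step. The forward step must hydrolyse two ketals at an acidity that the ester between the rings survives, and must release the ketones with no base present.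

21 to 19 and 14, through 20. The acyl C–O bond between the C1 carbonyl of ring A and the C4 oxygen of ring B is cut. It is the only link between the rings, and the two pieces have the same skeleton. The molecule is halved. The forward step must acylate the free C4 hydroxyl of 14 and not the hydrogen-bonded C2 hydroxyl, and must activate the hindered acid 19 without setting acid free.

19 to 14, by way of 18 and 16. The O–CH3 bond on C4, the O–CH2Ph bond on C2 and the acid–ester relation are traced back. Ring A is ring B with a methyl group on the C4 oxygen, so it is derived from the same intermediate and not built on its own. One ring synthesis then does the work of two, and the key step is run once. The forward steps must methylate only the hydroxyl that is not hydrogen-bonded, and must hydrolyse a 2,6-disubstituted ester without touching the ketal.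

14 to 12. Ring bond C1–C6 (C2–C7 of the chain) is cut. A benzene ring with four substituents unravels to a linear chain whose carbonyls stand where the ring oxygens are. The only question left is the mode of folding. The forward step therefore needs a chain that can fold in one way only: C9 masked, a poorly electrophilic ester, and a weak base.

12 to 9 and 10, through 11. The ester C1–O bond is cut. The free triketo ester is too reactive to carry through strong-base chemistry, whereas the dioxinone ring of 9 hides C1 to C3 and releases them on heating. The gain is a robust precursor. The forward step needs capture of 11 by 10 to outrun capture by an internal enol oxygen.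

9 to 8 and 5. Chain bond C6–C7 is cut, a Claisen-type disconnection beside a ketone. It gives a nucleophile holding C1 to C6 and an electrophile holding C7 to C14, two pieces of similar size. The forward step needs acylation at the terminal carbon of a dianion only, a single addition, and an acyl donor that resists α-deprotonation.

8 to 6 and 7. Chain bond C4–C5 is cut. The vinylogous enolate of 6 is acylated at its γ-carbon, which leads to two commercial compounds. The product is more acidic than 6, so the forward step needs an excess of enolate.

5 to 3 and 4, then 3 to 1 and 2. The amide C–N bond and the two ketal C–O bonds are cut. The C9 carbonyl must be masked before any enolate is made, and the amide comes directly from the ester. This reaches commercial 1. The forward ketalisation must be driven by removal of water.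

## Other disconnections considered

Alternative 1: The cut is in ring A, at the bond from C1 to the carboxyl carbon and at the bond from C6 to the benzylic CH2; both would be formed across an aryne.

- Forward key step: fluoride would release the aryne from 3,5-dimethoxy-2-(trimethylsilyl)phenyl trifluoromethanesulfonate A1. The anion of dibenzyl malonate A2 would attack the aryne carbon meta to the flanking methoxy group. The aryl anion left ortho to that methoxy group would take one ester group from the malonate carbon through a four-membered alkoxide, giving benzyl 2-[2-(benzyloxy)-2-oxoethyl]-4,6-dimethoxybenzoate A3.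
- In favour: the arene is bought and not made, and the two ortho carbon substituents go in together under nearly neutral conditions. The regiochemistry follows from the inductive effect of the flanking methoxy group, so no folding mode has to be controlled. On regiocontrol this alternative is the equal of the chosen plan, and on mildness of the key step it is the better.
- Against it here: A3 is still far from ring A.
  - The aliphatic ester would have to become a pentyl ketone in the presence of the aryl ester, through intermediates of the homophthalic type that close readily to anhydrides or isocoumarins.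
  - The C2 methyl ether would have to be cleaved selectively by a Lewis acid that neither a ketal nor the ester between the rings would survive.
  - A1 itself needs several steps.
  - Ring B is not served: it needs a free C4 oxygen, hence a second aryne precursor with removable ethers or a harsh double demethylation.
- Comparison: in mechanism, the insertion is a polar addition followed by acyl transfer and has no competing ring closure, whereas the chosen aldol has to win against other closures. In structure, the chosen plan gives in 14 two free phenols already told apart by hydrogen bonding, with the ketone in place and masked, and it supplies both rings. In step economy, the alternative would need about ten steps for ring A alone and a separate route for ring B, against nine steps to both halves (14 and 19) in the chosen plan.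

Alternative 2: The cut is at ring bonds C1–C6 and C2–C3, at the oxidation level of a cyclohexane-1,3-dione.

- Forward key step: the sodium salt of A2 would add to the β-carbon of (E)-5-(2-pentyl-1,3-dioxolan-2-yl)pent-3-en-2-one A4 (Michael addition, bond C1–C6). The methyl ketone enolate so formed would attack one malonate ester (Claisen closure, bond C2–C3) to give racemic benzyl 2-hydroxy-4-oxo-6-[(2-pentyl-1,3-dioxolan-2-yl)methyl]cyclohex-1-ene-1-carboxylate A5, which would later be dehydrogenated to 14.
- In favour: cheap reagents, no cryogenic strong base, and a substitution pattern that follows from the connectivity of the two components, with no competing mode of closure. On certainty of the ring-forming step and on ease of scale-up this alternative is the better. Because it converges on 14, everything after step 6 would stay as planned.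
- Against it here: A5 is two hydrogens short of the arene.
  - The aromatisation (halogenation and dehydrohalogenation, or dehydrogenation over a metal with heating) sets acid free or needs heat, so the dioxolane, the benzyl ester and the electron-rich ring being formed are at risk of cleavage or over-halogenation.
  - A4 has a CH2 between the enone and the ketal carbon. The base of the key step can deprotonate it, which invites deconjugation or a vinylogous β-elimination that opens the dioxolane.
  - The stereocentre of A5 does not matter, since it is destroyed.
- Comparison: in mechanism, both plans close the ring by carbonyl condensation of a stabilised enolate, but the chosen plan reaches the aromatic oxidation level directly and is driven by aromatisation. In step economy, A4 would take about two steps from 3, so 14 would be reached in about five steps against six; on count alone the alternative is slightly the better. It pays for this with an oxidation that is the step least compatible with the protecting groups.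

Alternative 3: The cut is at ring bonds C1–C2 and C5–C6 of ring A, which would be built last, on the ester that already joins it to ring B.

- Forward key step: benzyl 2-(benzyloxy)-4-hydroxy-6-[(2-pentyl-1,3-dioxolan-2-yl)methyl]benzoate A6 would be esterified with 4-(2-pentyl-1,3-dioxolan-2-yl)but-2-ynoic acid A7 to the aryl alkynoate A8. A8 would then be heated with 1,3-dimethoxy-1-(trimethylsilyloxy)buta-1,3-diene A9. The [4+2] adduct would lose one methoxy group as the alcohol, and its silyl group on acidic work-up, to give benzyl 2-(benzyloxy)-4-({2-hydroxy-4-methoxy-6-[(2-pentyl-1,3-dioxolan-2-yl)methyl]benzoyl}oxy)-6-[(2-pentyl-1,3-dioxolan-2-yl)methyl]benzoate A10.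
- In favour: the ester between the rings would be made from a slim alkynoic acid and not from a 2,6-disubstituted benzoic acid, so the hardest bond of the chosen plan (step 10) becomes easy; here the alternative is the better. The diene delivers the C2 hydroxyl and the C4 methoxy of ring A in final form, so steps 7 and 8 have no counterpart; again the better. Regiochemistry follows from the polarisation of diene and dienophile.
- Against it here:
  - A8 is an activated aryl ester and A9 a strong carbon nucleophile, so acyl transfer or open-chain conjugate addition may replace cycloaddition.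
  - An alkynoate substituted on its β-carbon is a slow dienophile, and at the temperature needed the CH2 between alkyne and ketal can isomerise to the allene.
  - A6 has the benzyl group on the hydrogen-bonded oxygen and the free hydroxyl on the reactive position, the reverse of what direct benzylation of 14 would give, so a detour of protection and deprotection is needed.
  - A7 needs several steps.
  - Ring B must still come from elsewhere, most simply from step 6 of the chosen plan.
- Comparison: in structure, the alternative does not replace the chosen key step but adds a second ring construction to it, and it commits all of ring B to an uncertain thermal step. In mechanism, a cycloaddition under neutral conditions is the equal of the chosen aldol in mildness. In step economy, about three steps from 14 to A6, about four to A7, two for esterification and cycloaddition and two for deprotection make it longer than the twelve steps of the chosen plan.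

Key step: step 6

## Steps

Step 1
Reactants: 1 methyl 3-oxooctanoate; 2 ethane-1,2-diol
Product: 3 methyl 2-(2-pentyl-1,3-dioxolan-2-yl)acetate
Conditions: HO(CH2)2OH (3 equiv), TsOH·H2O (cat.), toluene, reflux, Dean–Stark trap
Reagents that add atoms: ethane-1,2-diol (compound 2), OCCO
Why: Acid-catalysed ketalisation of the ketone of a β-keto ester with azeotropic removal of water; the ester carbonyl does not react, and the dioxolane masks the future C9 carbonyl before any enolate chemistry is run.

Step 2
Reactants: 3 methyl 2-(2-pentyl-1,3-dioxolan-2-yl)acetate; 4 N,O-dimethylhydroxylamine hydrochloride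
Product: 5 N-methoxy-N-methyl-2-(2-pentyl-1,3-dioxolan-2-yl)acetamide
Conditions: MeNH(OMe)·HCl (1.5 equiv), i-PrMgCl (3 equiv), THF, −20 to 0 °C; aq. NH4Cl
Reagents that add atoms: N,O-dimethylhydroxylamine hydrochloride (compound 4), CNOC.Cl
Why: Direct aminolysis of the methyl ester by the chloromagnesium amide of the hydroxylamine (Weinreb amide formation from an ester); the ketal is inert to the Grignard base at low temperature.

Step 3
Reactants: 6 2,2,6-trimethyl-4H-1,3-dioxin-4-one; 7 acetyl chloride
Product: 8 2,2-dimethyl-6-(2-oxopropyl)-4H-1,3-dioxin-4-one
Conditions: 6 (2 equiv), LiN(SiMe3)2 (2 equiv), THF, −78 °C; then AcCl (1 equiv), −78 to −40 °C; aq. NH4Cl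
Reagents that add atoms: acetyl chloride (compound 7), CC(=O)Cl
Why: Kinetic deprotonation of the C6 methyl group gives the vinylogous lithium enolate, which is acylated at its γ-carbon (crossed Claisen condensation); the product is more acidic than 6 and takes up a second equivalent of enolate, hence the twofold excess.

Step 4
Reactants: 8 2,2-dimethyl-6-(2-oxopropyl)-4H-1,3-dioxin-4-one; 5 N-methoxy-N-methyl-2-(2-pentyl-1,3-dioxolan-2-yl)acetamide
Product: 9 6-[2,4-dioxo-5-(2-pentyl-1,3-dioxolan-2-yl)pentyl]-2,2-dimethyl-4H-1,3-dioxin-4-one
Conditions: LiN(i-Pr)2 (2.2 equiv), THF, −78 °C; then 5 (0.9 equiv), −78 to −30 °C; aq. NH4Cl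
Reagents that add atoms: none
Why: Double deprotonation of 8 gives a dianion whose terminal carbanion is the more nucleophilic site (Claisen-type acylation of a dianion); the N-methoxy-N-methylamide forms a chelated tetrahedral adduct that stops a second addition and is less easily deprotonated at its α-carbon than an imidazolide or acid chloride.

Step 5
Reactants: 9 6-[2,4-dioxo-5-(2-pentyl-1,3-dioxolan-2-yl)pentyl]-2,2-dimethyl-4H-1,3-dioxin-4-one; 10 benzyl alcohol
Product: 12 benzyl 3,5,7-trioxo-8-(2-pentyl-1,3-dioxolan-2-yl)octanoate, via acylketene 11 (not isolated)
Conditions: BnOH (1.5 equiv), toluene, 110 °C; concentrated and used crude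
Reagents that add atoms: benzyl alcohol (compound 10), OCc1ccccc1
Why: Retro-hetero-Diels–Alder cleavage of the dioxinone expels acetone and gives acylketene 11, which benzyl alcohol captures as the β-keto ester (dioxinone thermolysis with ketene trapping); 12 is sensitive and is therefore not purified.

Step 6
Reactants: 12 benzyl 3,5,7-trioxo-8-(2-pentyl-1,3-dioxolan-2-yl)octanoate
Product: 14 benzyl 2,4-dihydroxy-6-[(2-pentyl-1,3-dioxolan-2-yl)methyl]benzoate, via aldol adduct 13 (not isolated)
Conditions: Cs2CO3 (2 equiv), i-PrOH/THF (1:1), 0 °C to rt; then AcOH to pH 5
Reagents that add atoms: none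
Why: Cs2CO3 deprotonates the doubly activated C2 methylene of 12, and the enolate adds to the C7 ketone, the only ketone that gives a six-membered ring from C2, forming ring bond C1–C6 of ring B in aldol 13; E1cB loss of water across C2–C7 and enolisation of the C3 and C5 carbonyls then give the benzene ring, which makes the sequence irreversible. The closest known reaction type is the base-mediated aldol aromatisation of 3,5,7-triketo esters released from diketo-dioxinones (biomimetic resorcylate synthesis). The closure is exo-trig at the carbonyl and is classed as 6-(enolendo)-exo-trig, because the enolate double bond C2=C3 lies inside the new ring; it is an allowed mode. No stereocentre remains, since the two centres of 13 vanish on aromatisation. The step needs C2-to-C7 aldol closure and not C4-to-C9 aldol, acylation of C6 by the ester (Claisen mode) or closure through oxygen to a 4-hydroxy-2-pyranone: the dioxolane removes C9 as an electrophile, the benzyl ester is a poor acyl donor once C2 is enolised, and carbonate is too weak to deprotonate C8, so β-elimination that would open the dioxolane should not compete. 2-Propanol replaces methanol so that the benzyl ester cannot be exchanged, and acetic acid replaces mineral acid so that the ketal survives.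

Step 7
Reactants: 14 benzyl 2,4-dihydroxy-6-[(2-pentyl-1,3-dioxolan-2-yl)methyl]benzoate; 15 iodomethane
Product: 16 benzyl 2-hydroxy-4-methoxy-6-[(2-pentyl-1,3-dioxolan-2-yl)methyl]benzoate
Conditions: MeI (1.05 equiv), K2CO3 (1.1 equiv), acetone, rt
Reagents that add atoms: iodomethane (compound 15), CI
Why: Williamson ether synthesis under weak-base control: the C4 hydroxyl (para to the ester, not hydrogen-bonded) is more acidic and more nucleophilic than the C2 hydroxyl held in a hydrogen bond to the ester carbonyl, so one equivalent of iodomethane should go to C4 only.

Step 8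
Reactants: 16 benzyl 2-hydroxy-4-methoxy-6-[(2-pentyl-1,3-dioxolan-2-yl)methyl]benzoate; 17 benzyl bromide
Product: 18 benzyl 2-(benzyloxy)-4-methoxy-6-[(2-pentyl-1,3-dioxolan-2-yl)methyl]benzoate
Conditions: BnBr (1.3 equiv), K2CO3 (2 equiv), DMF, 60 °C
Reagents that add atoms: benzyl bromide (compound 17), BrCc1ccccc1
Why: Williamson benzylation of the hydrogen-bonded C2 hydroxyl under more forcing conditions; the benzyl ether prevents self-acylation in step 10 and leaves together with the benzyl ester in step 12.

Step 9
Reactants: 18 benzyl 2-(benzyloxy)-4-methoxy-6-[(2-pentyl-1,3-dioxolan-2-yl)methyl]benzoate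
Product: 19 2-(benzyloxy)-4-methoxy-6-[(2-pentyl-1,3-dioxolan-2-yl)methyl]benzoic acid
Conditions: KOH (10 equiv), DMSO/H2O (4:1), 90 °C; then cold 10% aq. citric acid to pH 4, rapid extraction
Reagents that add atoms: potassium hydroxide, [K+].[OH-]
Why: Saponification of a hindered 2,6-disubstituted benzoate needs the poorly solvated hydroxide of aqueous DMSO; benzyl ether and dioxolane are stable to base, and the cold weak-acid work-up keeps the ketal.

Step 10
Reactants: 19 2-(benzyloxy)-4-methoxy-6-[(2-pentyl-1,3-dioxolan-2-yl)methyl]benzoic acid; 14 benzyl 2,4-dihydroxy-6-[(2-pentyl-1,3-dioxolan-2-yl)methyl]benzoate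
Product: 21 benzyl 4-({2-(benzyloxy)-4-methoxy-6-[(2-pentyl-1,3-dioxolan-2-yl)methyl]benzoyl}oxy)-2-hydroxy-6-[(2-pentyl-1,3-dioxolan-2-yl)methyl]benzoate, via acid chloride 20 (not isolated)
Conditions: Me2C=C(Cl)NMe2 (1.2 equiv), CH2Cl2, 0 °C to rt; then 14 (1.0 equiv), Et3N (2.5 equiv), DMAP (0.2 equiv), 0 °C to rt
Reagents that add atoms: none
Why: The α-chloroenamine turns 19 into acid chloride 20 under neutral conditions without setting HCl free, so the dioxolane survives; DMAP-catalysed acylation (nucleophilic acyl substitution) then takes the free C4 hydroxyl of 14, the C2 hydroxyl being deactivated by its hydrogen bond to the ester and by its neighbours.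

Step 11
Reactants: 21 benzyl 4-({2-(benzyloxy)-4-methoxy-6-[(2-pentyl-1,3-dioxolan-2-yl)methyl]benzoyl}oxy)-2-hydroxy-6-[(2-pentyl-1,3-dioxolan-2-yl)methyl]benzoate
Product: 22 benzyl 4-{[2-(benzyloxy)-4-methoxy-6-(2-oxoheptyl)benzoyl]oxy}-2-hydroxy-6-(2-oxoheptyl)benzoate
Conditions: 1 M aq. HCl, THF, rt
Reagents that add atoms: water, O
Why: Acid-catalysed hydrolysis of the two dialkyl dioxolanes through oxocarbenium ions; aryl ester, benzyl ester and benzyl ether are stable to dilute aqueous acid at room temperature, and the ketones are set free with no base present, so they cannot enolise onto the aryl ester.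

Step 12
Reactants: 22 benzyl 4-{[2-(benzyloxy)-4-methoxy-6-(2-oxoheptyl)benzoyl]oxy}-2-hydroxy-6-(2-oxoheptyl)benzoate
Product: 23 microphyllinic acid, 2-hydroxy-4-{[2-hydroxy-4-methoxy-6-(2-oxoheptyl)benzoyl]oxy}-6-(2-oxoheptyl)benzoic acid
Conditions: H2 (1 atm), 10% Pd/C, EtOAc, rt
Reagents that add atoms: none
Why: Catalytic hydrogenolysis cleaves the benzyl ester and the benzyl ether and leaves the aryl ester and the non-conjugated ketones alone; ending under neutral conditions keeps the free salicylic-type acid away from acid and base.

## Compound list

1 | methyl 3-oxooctanoate | CCCCCC(=O)CC(=O)OC | starting material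
2 | ethane-1,2-diol | OCCO | starting material
3 | methyl 2-(2-pentyl-1,3-dioxolan-2-yl)acetate | CCCCCC1(CC(=O)OC)OCCO1 | intermediate
4 | N,O-dimethylhydroxylamine hydrochloride | CNOC.Cl | starting material
5 | N-methoxy-N-methyl-2-(2-pentyl-1,3-dioxolan-2-yl)acetamide | CCCCCC1(CC(=O)N(C)OC)OCCO1 | intermediate
6 | 2,2,6-trimethyl-4H-1,3-dioxin-4-one | CC1=CC(=O)OC(C)(C)O1 | starting material
7 | acetyl chloride | CC(=O)Cl | starting material
8 | 2,2-dimethyl-6-(2-oxopropyl)-4H-1,3-dioxin-4-one | CC(=O)CC1=CC(=O)OC(C)(C)O1 | intermediate
9 | 6-[2,4-dioxo-5-(2-pentyl-1,3-dioxolan-2-yl)pentyl]-2,2-dimethyl-4H-1,3-dioxin-4-one | CCCCCC1(CC(=O)CC(=O)CC2=CC(=O)OC(C)(C)O2)OCCO1 | intermediate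
10 | benzyl alcohol | OCc1ccccc1 | starting material
11 | 8-(2-pentyl-1,3-dioxolan-2-yl)oct-1-ene-1,3,5,7-tetrone (acylketene, not isolated) | CCCCCC1(CC(=O)CC(=O)CC(=O)C=C=O)OCCO1 | intermediate
12 | benzyl 3,5,7-trioxo-8-(2-pentyl-1,3-dioxolan-2-yl)octanoate | CCCCCC1(CC(=O)CC(=O)CC(=O)CC(=O)OCc2ccccc2)OCCO1 | intermediate
13 | benzyl 2-hydroxy-4,6-dioxo-2-[(2-pentyl-1,3-dioxolan-2-yl)methyl]cyclohexane-1-carboxylate (aldol adduct, not isolated; mixture of racemic diastereomers, both centres lost on aromatisation) | CCCCCC1(CC2(O)CC(=O)CC(=O)C2C(=O)OCc2ccccc2)OCCO1 | intermediate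
14 | benzyl 2,4-dihydroxy-6-[(2-pentyl-1,3-dioxolan-2-yl)methyl]benzoate | CCCCCC1(Cc2cc(O)cc(O)c2C(=O)OCc2ccccc2)OCCO1 | intermediate
15 | iodomethane | CI | starting material
16 | benzyl 2-hydroxy-4-methoxy-6-[(2-pentyl-1,3-dioxolan-2-yl)methyl]benzoate | CCCCCC1(Cc2cc(OC)cc(O)c2C(=O)OCc2ccccc2)OCCO1 | intermediate
17 | benzyl bromide | BrCc1ccccc1 | starting material
18 | benzyl 2-(benzyloxy)-4-methoxy-6-[(2-pentyl-1,3-dioxolan-2-yl)methyl]benzoate | CCCCCC1(Cc2cc(OC)cc(OCc3ccccc3)c2C(=O)OCc2ccccc2)OCCO1 | intermediate
19 | 2-(benzyloxy)-4-methoxy-6-[(2-pentyl-1,3-dioxolan-2-yl)methyl]benzoic acid | CCCCCC1(Cc2cc(OC)cc(OCc3ccccc3)c2C(=O)O)OCCO1 | intermediate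
20 | 2-(benzyloxy)-4-methoxy-6-[(2-pentyl-1,3-dioxolan-2-yl)methyl]benzoyl chloride (not isolated) | CCCCCC1(Cc2cc(OC)cc(OCc3ccccc3)c2C(=O)Cl)OCCO1 | intermediate
21 | benzyl 4-({2-(benzyloxy)-4-methoxy-6-[(2-pentyl-1,3-dioxolan-2-yl)methyl]benzoyl}oxy)-2-hydroxy-6-[(2-pentyl-1,3-dioxolan-2-yl)methyl]benzoate | CCCCCC1(Cc2cc(OC)cc(OCc3ccccc3)c2C(=O)Oc2cc(O)c(C(=O)OCc3ccccc3)c(CC3(CCCCC)OCCO3)c2)OCCO1 | intermediate
22 | benzyl 4-{[2-(benzyloxy)-4-methoxy-6-(2-oxoheptyl)benzoyl]oxy}-2-hydroxy-6-(2-oxoheptyl)benzoate | CCCCCC(=O)Cc1cc(OC)cc(OCc2ccccc2)c1C(=O)Oc1cc(O)c(C(=O)OCc2ccccc2)c(CC(=O)CCCCC)c1 | intermediate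
23 | microphyllinic acid, 2-hydroxy-4-{[2-hydroxy-4-methoxy-6-(2-oxoheptyl)benzoyl]oxy}-6-(2-oxoheptyl)benzoic acid (achiral) | CCCCCC(=O)Cc1cc(OC(=O)c2c(O)cc(OC)cc2CC(=O)CCCCC)cc(O)c1C(=O)O | target

## Step count and least certain steps

Total step count: 12. Longest linear sequence: 11 steps (steps 1, 2, 4, 5, 6, 7, 8, 9, 10, 11, 12); step 3 is a one-step side branch.

Step 6 (key step). The C7 carbonyl is flanked by the quaternary ketal carbon and may accept the C2 enolate slowly. Closure through the C5 enol oxygen onto the ester (pyranone formation), Claisen-mode closure, or β-elimination that opens the dioxolane could then take over. Fallback: set out from 9 and close the ring while the dioxinone is still intact (Et3N, CH2Cl2, rt). The carboxyl carbon is then locked in the heterocycle and cannot lactonise or take part in a Claisen closure. This should give 7-hydroxy-2,2-dimethyl-5-[(2-pentyl-1,3-dioxolan-2-yl)methyl]-4H-1,3-benzodioxin-4-one F1. Opening F1 with NaOBn (from BnOH and NaH, THF, rt to 50 °C; an excess is expected to be needed because the phenoxide slows the exchange) returns to the route at 14.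

Step 4. The dianion may act as a base toward the α-CH2 of 5 and not as a nucleophile, which stops the acylation and can lead to β-elimination opening of the dioxolane; conversion may also stay low. Fallback: set out from 5 and reduce it with (i-Bu)2AlH (THF, −78 °C) to 2-(2-pentyl-1,3-dioxolan-2-yl)acetaldehyde F2. Add the dianion of 8 (LiN(i-Pr)2, THF, −78 °C) to F2 in an aldol addition, which is much faster than amide acylation, to give racemic 6-[4-hydroxy-2-oxo-5-(2-pentyl-1,3-dioxolan-2-yl)pentyl]-2,2-dimethyl-4H-1,3-dioxin-4-one F3. Oxidising F3 with Dess–Martin periodinane (NaHCO3, CH2Cl2) returns to the route at 9.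

Step 10. Acylation by the doubly ortho-substituted acid chloride may be slow. The neighbouring dioxolane oxygen may attack the acyl chloride, or traces of acid may open the ketal, and some acylation at the hydrogen-bonded hydroxyl is possible. Fallback: set out from 16 and remove its benzyl ester by hydrogenolysis (H2, Pd/C, EtOAc) to give 2-hydroxy-4-methoxy-6-[(2-pentyl-1,3-dioxolan-2-yl)methyl]benzoic acid F4, whose hydrogen-bonded hydroxyl needs no protection. Condense F4 with 14 by carbodiimide activation (N,N'-dicyclohexylcarbodiimide, toluene, rt, the classical depside coupling) to benzyl 2-hydroxy-4-({2-hydroxy-4-methoxy-6-[(2-pentyl-1,3-dioxolan-2-yl)methyl]benzoyl}oxy)-6-[(2-pentyl-1,3-dioxolan-2-yl)methyl]benzoate F5. Ketal hydrolysis (1 M aq. HCl, THF) gives benzyl 2-hydroxy-4-{[2-hydroxy-4-methoxy-6-(2-oxoheptyl)benzoyl]oxy}-6-(2-oxoheptyl)benzoate F6, and hydrogenolysis of F6 returns to the route at 23. This path also bypasses steps 8 and 9.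

Step 11. Hydrolysis of the second ketal may stall. Prolonged acid may instead promote enol-lactonisation of a freed ketone onto the benzyl ester or onto the aryl ester, with loss of the alcohol or cleavage of the link between the rings. Fallback: reverse the order of the two deprotections. Set out from 21 and hydrogenolyse first (H2, Pd/C, EtOAc) to 2-hydroxy-4-({2-hydroxy-4-methoxy-6-[(2-pentyl-1,3-dioxolan-2-yl)methyl]benzoyl}oxy)-6-[(2-pentyl-1,3-dioxolan-2-yl)methyl]benzoic acid F7, so that no benzyl ester is present as a leaving group when the ketones appear. Hydrolysing the ketals of F7 under buffered conditions (pyridinium p-toluenesulfonate, aqueous acetone, rt) returns to the route at 23.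

## Further compounds

F1 | step 6 | 7-hydroxy-2,2-dimethyl-5-[(2-pentyl-1,3-dioxolan-2-yl)methyl]-4H-1,3-benzodioxin-4-one | CCCCCC1(Cc2cc(O)cc3OC(C)(C)OC(=O)c23)OCCO1
F2 | step 4 | 2-(2-pentyl-1,3-dioxolan-2-yl)acetaldehyde | CCCCCC1(CC=O)OCCO1
F3 | step 4 | 6-[4-hydroxy-2-oxo-5-(2-pentyl-1,3-dioxolan-2-yl)pentyl]-2,2-dimethyl-4H-1,3-dioxin-4-one (racemic) | CCCCCC1(CC(O)CC(=O)CC2=CC(=O)OC(C)(C)O2)OCCO1
F4 | step 10 | 2-hydroxy-4-methoxy-6-[(2-pentyl-1,3-dioxolan-2-yl)methyl]benzoic acid | CCCCCC1(Cc2cc(OC)cc(O)c2C(=O)O)OCCO1
F5 | step 10 | benzyl 2-hydroxy-4-({2-hydroxy-4-methoxy-6-[(2-pentyl-1,3-dioxolan-2-yl)methyl]benzoyl}oxy)-6-[(2-pentyl-1,3-dioxolan-2-yl)methyl]benzoate | CCCCCC1(Cc2cc(OC)cc(O)c2C(=O)Oc2cc(O)c(C(=O)OCc3ccccc3)c(CC3(CCCCC)OCCO3)c2)OCCO1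
F6 | step 10 | benzyl 2-hydroxy-4-{[2-hydroxy-4-methoxy-6-(2-oxoheptyl)benzoyl]oxy}-6-(2-oxoheptyl)benzoate | CCCCCC(=O)Cc1cc(OC)cc(O)c1C(=O)Oc1cc(O)c(C(=O)OCc2ccccc2)c(CC(=O)CCCCC)c1
F7 | step 11 | 2-hydroxy-4-({2-hydroxy-4-methoxy-6-[(2-pentyl-1,3-dioxolan-2-yl)methyl]benzoyl}oxy)-6-[(2-pentyl-1,3-dioxolan-2-yl)methyl]benzoic acid | CCCCCC1(Cc2cc(OC)cc(O)c2C(=O)Oc2cc(O)c(C(=O)O)c(CC3(CCCCC)OCCO3)c2)OCCO1
A1 | alternative 1 | 3,5-dimethoxy-2-(trimethylsilyl)phenyl trifluoromethanesulfonate | COc1cc(OC)c([Si](C)(C)C)c(OS(=O)(=O)C(F)(F)F)c1
A2 | alternative 1 | dibenzyl malonate | O=C(CC(=O)OCc1ccccc1)OCc1ccccc1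
A3 | alternative 1 | benzyl 2-[2-(benzyloxy)-2-oxoethyl]-4,6-dimethoxybenzoate | COc1cc(OC)c(C(=O)OCc2ccccc2)c(CC(=O)OCc2ccccc2)c1
A4 | alternative 2 | (E)-5-(2-pentyl-1,3-dioxolan-2-yl)pent-3-en-2-one | CCCCCC1(C/C=C/C(C)=O)OCCO1
A5 | alternative 2 | benzyl 2-hydroxy-4-oxo-6-[(2-pentyl-1,3-dioxolan-2-yl)methyl]cyclohex-1-ene-1-carboxylate (racemic, one enantiomer drawn) | O=C(OCc1ccccc1)C1=C(O)CC(=O)C[C@@H]1CC2(CCCCC)OCCO2
A6 | alternative 3 | benzyl 2-(benzyloxy)-4-hydroxy-6-[(2-pentyl-1,3-dioxolan-2-yl)methyl]benzoate | CCCCCC1(Cc2cc(O)cc(OCc3ccccc3)c2C(=O)OCc2ccccc2)OCCO1
A7 | alternative 3 | 4-(2-pentyl-1,3-dioxolan-2-yl)but-2-ynoic acid | CCCCCC1(CC#CC(=O)O)OCCO1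
A8 | alternative 3 | benzyl 2-(benzyloxy)-6-[(2-pentyl-1,3-dioxolan-2-yl)methyl]-4-{[4-(2-pentyl-1,3-dioxolan-2-yl)but-2-ynoyl]oxy}benzoate | CCCCCC1(CC#CC(=O)Oc2cc(CC3(CCCCC)OCCO3)c(C(=O)OCc3ccccc3)c(OCc3ccccc3)c2)OCCO1
A9 | alternative 3 | 1,3-dimethoxy-1-(trimethylsilyloxy)buta-1,3-diene | C=C(OC)C=C(OC)O[Si](C)(C)C
A10 | alternative 3 | benzyl 2-(benzyloxy)-4-({2-hydroxy-4-methoxy-6-[(2-pentyl-1,3-dioxolan-2-yl)methyl]benzoyl}oxy)-6-[(2-pentyl-1,3-dioxolan-2-yl)methyl]benzoate | CCCCCC1(Cc2cc(OC)cc(O)c2C(=O)Oc2cc(CC3(CCCCC)OCCO3)c(C(=O)OCc3ccccc3)c(OCc3ccccc3)c2)OCCO1
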